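**Conventions and assumption.** Atom labels use ent-kaurane numbering: ring A = C1–C5, C10; C18 = methyl; C19–O–C6(=O) is the γ-lactone; C20–O–C7(=O) is the δ-lactone; C8 and C13 are the bridgeheads; C15 is the ketone; C16=C17 is the methylene. Assumption: configuration is taken exactly from the SMILES (4R,5R,8S,9S,10R,11R,13S; 11-OH cis to C10). Centres left undefined in intermediates (acetal carbon, C10 carbinol, C8 and C16 α-carbons) are mixtures that converge.

## Retrosynthetic overview

1. The enone is unveiled last by dehydration at C17; the bicyclo[3.2.1]octane (C8–C14) comes from transannular alkylation of a β-keto δ-lactone in a cycloheptanone.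
2. The cycloheptanone and the free 11-OH come from SmI2 opening of an 8-oxabicyclo[3.2.1]octan-2-one; the δ-lactone comes from C20-OH transesterifying the C7 ester.
3. Key union: the C9–C10 bond is made by a photoredox Giese coupling of a C10 tertiary radical (West, ten carbons) with an enone ester (East, ten carbons).
4. West: 3-methylcyclohexenone → Cu-catalysed conjugate addition (C4) → C6/C19 cis-fused acetal → C10 carbinol → γ-lactone. East: furan + allyloxyacetaldehyde → Achmatowicz → asymmetric intramolecular oxidopyrylium [5+2] (C11, C13) → ether opening (C14–Br) → carbonylation (C7).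
5. Ring order: γ-lactone on ring A; oxabicycle of East; after union the δ-lactone, then rings C and D together in the transannular closure.

## West fragment (steps 1–8)

**Step 1**
Reactants: 1, 3-methylcyclohex-2-en-1-one; 2, vinylmagnesium bromide
Product: 3, (S)-trimethyl[(3-methyl-3-vinylcyclohex-1-en-1-yl)oxy]silane
Conditions: 2 + Me2AlCl (gives vinyl-AlMe2); CuTC (5 mol %), chiral phosphoramidite/aminophosphine ligand (10 mol %), Et2O, −30 °C; then TMSOTf, Et3N
Reagents that add atoms: trimethylsilyl triflate, C[Si](C)(C)OS(=O)(=O)C(F)(F)F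
Why: Cu-catalysed asymmetric conjugate addition of the vinylalane sets the C4 quaternary centre (ligand enantiomer chosen for S), and silyl trapping of the aluminium enolate fixes the enol ether regiospecifically at C5=C10.

**Step 2**
Reactants: 3
Product: 4, (3S)-2-(dimethoxymethyl)-3-methyl-3-vinylcyclohexan-1-one (C2 epimers)
Conditions: HC(OMe)3, BF3·OEt2, CH2Cl2, −78 °C
Reagents that add atoms: trimethyl orthoformate, COC(OC)OC
Why: Mukaiyama-type alkylation of the silyl enol ether by the dimethoxycarbenium ion installs C6 at C5 only; the C5 configuration is corrected in step 4.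

**Step 3**
Reactants: 4
Product: 5, (1R)-2-(dimethoxymethyl)-1-methyl-3-oxocyclohexane-1-carbaldehyde
Conditions: O3, CH2Cl2, −78 °C; PPh3
Reagents that add atoms: ozone, [O-][O+]=O
Why: Ozonolysis of the only C=C trims the vinyl group to the C19 aldehyde.

**Step 4**
Reactants: 5
Product: 6, (3aR,7aS)-1-methoxy-3a-methylhexahydroisobenzofuran-7(1H)-one (cis-fused, anomers)
Conditions: LiAlH(Ot-Bu)3, THF, −78 °C; then CSA (5 mol %), MeOH, 40 °C
Reagents that add atoms: none
Why: The hindered hydride reduces the aldehyde in preference to the ketone, and acid-catalysed transacetalisation in MeOH closes the five-membered acetal while C5 (α to the ketone) equilibrates to the favoured cis ring fusion, setting C5 relative to C4.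

**Step 5**
Reactants: 6
Product: 7, (3aR,7aR)-1-methoxy-3a-methylhexahydro-1H-spiro[isobenzofuran-7,2'-oxirane]
Conditions: Me3S+ I−, n-BuLi, THF, −10 to 0 °C
Reagents that add atoms: trimethylsulfonium iodide, C[S+](C)C.[I-]
Why: Corey–Chaykovsky epoxidation adds C20 to the C10 ketone; the C10 configuration is irrelevant because C10 later becomes a planar radical.

**Step 6**
Reactants: 7
Product: 8, [(3aR,7aR)-7-hydroxy-1-methoxy-3a-methyloctahydroisobenzofuran-7-yl]methyl acetate
Conditions: CsOAc, 18-crown-6, DMF, 90 °C
Reagents that add atoms: cesium acetate, CC(=O)[O-].[Cs+]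
Why: SN2 opening of the 2,2-disubstituted epoxide by acetate occurs at the CH2 terminus, giving the tertiary C10 alcohol and the C20 acetate.

**Step 7**
Reactants: 8
Product: 9, [(3aR,7aR)-7-hydroxy-3a-methyl-1-oxooctahydroisobenzofuran-7-yl]methyl acetate
Conditions: CrO3, H2SO4, acetone/H2O (Jones), 0 °C
Reagents that add atoms: water, O
Why: Jones oxidation hydrolyses the cyclic methyl acetal and oxidises the lactol to the cis-fused γ-lactone; the tertiary alcohol and acetate are inert.

**Step 8**
Reactants: 9
Product: 10, cesium 2-{[(3aR,7aR)-7-(acetoxymethyl)-3a-methyl-1-oxooctahydroisobenzofuran-7-yl]oxy}-2-oxoacetate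
Conditions: ClCOCO2Me, Et3N, DMAP, CH2Cl2, 0 °C; then CsOH·H2O (1.0 equiv), THF/H2O, 0 °C
Reagents that add atoms: methyl chlorooxoacetate, COC(=O)C(=O)Cl; cesium hydroxide, [Cs+].[OH-]
Why: Acylation of the tertiary alcohol followed by selective hydrolysis of the far more reactive oxalate methyl ester gives the radical precursor.

## East fragment (steps 9–17)

**Step 9**
Reactants: 11, allyl glycidyl ether
Product: 12, 2-(allyloxy)acetaldehyde
Conditions: H5IO6, THF/H2O, rt
Reagents that add atoms: water, O
Why: Periodic acid hydrolyses the epoxide and cleaves the resulting diol, releasing formaldehyde.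

**Step 10**
Reactants: 12; 13, furan
Product: 14, (±)-2-(allyloxy)-1-(furan-2-yl)ethan-1-ol
Conditions: 13, n-BuLi, THF, −78 to 0 °C; then 12, −78 °C
Reagents that add atoms: none
Why: 2-Furyllithium adds to the aldehyde; the carbinol centre is destroyed in step 13, so the racemate is sufficient.

**Step 11**
Reactants: 14
Product: 15, 2-[(allyloxy)methyl]-6-hydroxy-2H-pyran-3(6H)-one
Conditions: NBS, NaHCO3, NaOAc, THF/H2O 4:1, 0 °C
Reagents that add atoms: water, O
Why: Achmatowicz oxidative ring expansion; the furan is far more electron-rich than the terminal alkene.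

**Step 12**
Reactants: 15
Product: 16, 6-[(allyloxy)methyl]-5-oxo-5,6-dihydro-2H-pyran-2-yl 4-(methylthio)benzoate
Conditions: 4-(MeS)C6H4COCl, Et3N, DMAP (cat.), CH2Cl2, −78 to 0 °C
Reagents that add atoms: 4-(methylthio)benzoyl chloride, CSc1ccc(cc1)C(Cl)=O
Why: Acylation of the hemiacetal installs the leaving group needed to generate the pyrylium.

**Step 13**
Reactants: 16
Product: 17, (1R,5R,7R)-8-oxabicyclo[3.2.1]oct-3-en-2-one with C1 and C7 (exo) joined by a CH2–O–CH2 bridge (fused tetrahydrofuran)
Conditions: chiral primary aminothiourea (15 mol %), N,N'-bis[3,5-(CF3)2C6H3]thiourea (15 mol %), AcOH (15 mol %), toluene, 40 °C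
Reagents that add atoms: none
Why: Enantioselective intramolecular oxidopyrylium (aminopyrylium) [5+2] cycloaddition; the three-atom tether forces the internal alkene carbon onto C16 with exo fusion, and the catalyst enantiomer is chosen to set C11 (R), C13 and C16.

**Step 14**
Reactants: 17
Product: 18, (1R,5R,7S)-7-(bromomethyl)-1-(hydroxymethyl)-8-oxabicyclo[3.2.1]oct-3-en-2-one
Conditions: Me2BBr, Et3N (cat.), CH2Cl2, −78 to 0 °C; aq NaHCO3
Reagents that add atoms: bromodimethylborane, CB(C)Br
Why: Boron activates the more basic tetrahydrofuran oxygen and bromide opens it by SN2 at C14 rather than at neopentyl C17; the bridging ether (bridgehead, α-keto) cannot react.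

**Step 15**
Reactants: 18
Product: 19, (1R,5R,7S)-7-(bromomethyl)-1-{[(tert-butyldimethylsilyl)oxy]methyl}-8-oxabicyclo[3.2.1]oct-3-en-2-one
Conditions: TBSCl, imidazole, DMF, rt
Reagents that add atoms: tert-butyldimethylsilyl chloride, CC(C)(C)[Si](C)(C)Cl
Why: Silylation stops the bromo alcohol re-closing and keeps C17–O a poor leaving group through step 20.

**Step 16**
Reactants: 19
Product: 20, the 3-iodo enone of 19
Conditions: I2, pyridine, CH2Cl2, 0 °C to rt
Reagents that add atoms: iodine, II
Why: Johnson α-iodination of the enone (addition–elimination via pyridine) functionalises C8.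

**Step 17**
Reactants: 20
Product: 21, methyl (1R,5R,7S)-7-(bromomethyl)-1-{[(tert-butyldimethylsilyl)oxy]methyl}-2-oxo-8-oxabicyclo[3.2.1]oct-3-ene-3-carboxylate
Conditions: Pd(OAc)2, PPh3, CO (1 atm), MeOH, i-Pr2NEt, DMF, 50 °C
Reagents that add atoms: carbon monoxide, [C-]#[O+]; methanol, CO
Why: Pd-catalysed methoxycarbonylation of the vinyl iodide installs C7 and makes the enone a doubly activated radical acceptor; the primary alkyl bromide does not undergo oxidative addition under these conditions.

## Union and endgame (steps 18–23)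

**Step 18**
Reactants: 10 (1.2 equiv); 21
Product: 22, methyl (1R,4R,5R,7S)-4-[(3aR,7R,7aR)-7-(acetoxymethyl)-3a-methyl-1-oxooctahydroisobenzofuran-7-yl]-7-(bromomethyl)-1-{[(tert-butyldimethylsilyl)oxy]methyl}-2-oxo-8-oxabicyclo[3.2.1]octane-3-carboxylate (C8 epimers)
Conditions: Ir[dF(CF3)ppy]2(dtbbpy)PF6 (2 mol %), DME/DMF 3:1, H2O (10 equiv), blue LEDs, 60 °C
Reagents that add atoms: none
Why: Photoredox oxidation of the oxalate and loss of two CO2 gives the tertiary C10 radical, which undergoes Giese addition at C9; attack on the exo face (syn to the oxygen bridge) places C10 cis to the C11 oxygen, and attack on the convex face of the cis-fused lactone (anti to C5–C6) sets C10.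

**Step 19**
Reactants: 22
Product: 23, the spiro β-keto δ-lactone (C20–O–C7) of 22, with oxabicycle, C14–Br and C17–OTBS intact
Conditions: K2CO3, MeOH, 0 °C; then PPTS, toluene, 80 °C
Reagents that add atoms: none
Why: Acetate methanolysis frees C20-OH, which transesterifies the β-keto methyl ester to close the six-membered lactone.

**Step 20**
Reactants: 23
Product: 24, the cycloheptanone β-keto lactone with free 11-OH, C13–CH2Br and C16–CH2OTBS
Conditions: SmI2 (2.5 equiv), THF/MeOH, −78 °C
Reagents that add atoms: none
Why: Ketyl formation at C15 and reductive cleavage of the aligned α C16–O bond opens the oxygen bridge; C11–O is never broken, so 11-OH retains its configuration, and the bromide and lactones survive at −78 °C.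

**Step 21**
Reactants: 24
Product: 25, the tetracyclic bis-lactone with 11-OH, C15 ketone and C16–CH2OTBS (C16 epimers)
Conditions: K2CO3, NaI (cat.), DMF, 40 °C
Reagents that add atoms: none
Why: Only the β-keto lactone C8–H is acidic enough for carbonate, and its enolate is C-alkylated by C14–Br across the ring to form rings C and D; the CH2 bridge can span only one face, so C13 dictates the C8 configuration.

**Step 22**
Reactants: 25
Product: 26, the C17 primary alcohol of 25
Conditions: HF·pyridine, THF/pyridine, 0 °C to rt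
Reagents that add atoms: none
Why: Non-basic desilylation avoids retro-aldol loss of formaldehyde from the β-hydroxy ketone.

**Step 23**
Reactants: 26
Product: 27, ludongnin A
Conditions: MsCl (1.1 equiv), Et3N, CH2Cl2, −30 °C; then DBU, 0 °C to rt
Reagents that add atoms: none
Why: The primary alcohol is mesylated in preference to the hindered secondary 11-OH, and E1cB elimination through the C16 enolate gives the exo-methylene enone (bridgehead C13 cannot take part).

## Compound list

1 | 3-methylcyclohex-2-en-1-one | CC1=CC(=O)CCC1 | starting material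
2 | vinylmagnesium bromide | C=C[Mg]Br | starting material
3 | (S)-trimethyl[(3-methyl-3-vinylcyclohex-1-en-1-yl)oxy]silane | C=C[C@]1(C)CCCC(O[Si](C)(C)C)=C1 | intermediate
4 | (3S)-2-(dimethoxymethyl)-3-methyl-3-vinylcyclohexan-1-one | C=C[C@]1(C)CCCC(=O)C1C(OC)OC | intermediate
5 | (1R)-2-(dimethoxymethyl)-1-methyl-3-oxocyclohexane-1-carbaldehyde | O=C[C@]1(C)CCCC(=O)C1C(OC)OC | intermediate
6 | (3aR,7aS)-1-methoxy-3a-methylhexahydroisobenzofuran-7(1H)-one | COC1OC[C@]2(C)CCCC(=O)[C@H]12 | intermediate
7 | (3aR,7aR)-1-methoxy-3a-methylhexahydro-1H-spiro[isobenzofuran-7,2'-oxirane] | COC1OC[C@]2(C)CCCC3(CO3)[C@H]12 | intermediate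
8 | [(3aR,7aR)-7-hydroxy-1-methoxy-3a-methyloctahydroisobenzofuran-7-yl]methyl acetate | COC1OC[C@]2(C)CCCC(O)(COC(C)=O)[C@H]12 | intermediate
9 | [(3aR,7aR)-7-hydroxy-3a-methyl-1-oxooctahydroisobenzofuran-7-yl]methyl acetate | O=C1OC[C@]2(C)CCCC(O)(COC(C)=O)[C@H]12 | intermediate
10 | cesium oxalate of 9 (West fragment) | [Cs+].[O-]C(=O)C(=O)OC1(COC(C)=O)CCC[C@@]2(C)COC(=O)[C@H]21 | intermediate
11 | allyl glycidyl ether | C=CCOCC1CO1 | starting material
12 | 2-(allyloxy)acetaldehyde | C=CCOCC=O | intermediate
13 | furan | c1ccoc1 | starting material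
14 | (±)-2-(allyloxy)-1-(furan-2-yl)ethan-1-ol | C=CCOCC(O)c1ccco1 | intermediate
15 | 2-[(allyloxy)methyl]-6-hydroxy-2H-pyran-3(6H)-one | C=CCOCC1OC(O)C=CC1=O | intermediate
16 | 6-[(allyloxy)methyl]-5-oxo-5,6-dihydro-2H-pyran-2-yl 4-(methylthio)benzoate | C=CCOCC1OC(OC(=O)c2ccc(SC)cc2)C=CC1=O | intermediate
17 | (1R,5R,7R) [5+2] cycloadduct (oxabicyclooctenone with fused tetrahydrofuran) | O=C1C=C[C@H]2C[C@@H]3COC[C@@]13O2 | intermediate
18 | (1R,5R,7S)-7-(bromomethyl)-1-(hydroxymethyl)-8-oxabicyclo[3.2.1]oct-3-en-2-one | O=C1C=C[C@H]2C[C@H](CBr)[C@]1(CO)O2 | intermediate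
19 | TBS ether of 18 | O=C1C=C[C@H]2C[C@H](CBr)[C@]1(CO[Si](C)(C)C(C)(C)C)O2 | intermediate
20 | 3-iodo enone of 19 | O=C1C(I)=C[C@H]2C[C@H](CBr)[C@]1(CO[Si](C)(C)C(C)(C)C)O2 | intermediate
21 | enone methyl ester (East fragment) | O=C1C(C(=O)OC)=C[C@H]2C[C@H](CBr)[C@]1(CO[Si](C)(C)C(C)(C)C)O2 | intermediate
22 | Giese adduct (C9–C10 bond) | O=C1C(C(=O)OC)[C@H]([C@]3(COC(C)=O)CCC[C@@]5(C)COC(=O)[C@H]53)[C@H]2C[C@H](CBr)[C@]1(CO[Si](C)(C)C(C)(C)C)O2 | intermediate
23 | spiro β-keto δ-lactone, oxabicycle intact | O=C1C2C(=O)OC[C@]3(CCC[C@@]4(C)COC(=O)[C@H]43)[C@@H]2[C@H]5C[C@H](CBr)[C@]1(CO[Si](C)(C)C(C)(C)C)O5 | intermediate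
24 | cycloheptanone β-keto lactone with 11-OH | O=C1C2C(=O)OC[C@]3(CCC[C@@]4(C)COC(=O)[C@H]43)[C@@H]2[C@H](O)C[C@H](CBr)C1CO[Si](C)(C)C(C)(C)C | intermediate
25 | tetracycle, C16–CH2OTBS | CC(C)(C)[Si](C)(C)OCC1C(=O)[C@]23C[C@H]1C[C@@H](O)[C@H]2[C@@]1(CCC[C@@]2(C)COC(=O)[C@H]21)COC3=O | intermediate
26 | tetracycle, C16–CH2OH | OCC1C(=O)[C@]23C[C@H]1C[C@@H](O)[C@H]2[C@@]1(CCC[C@@]2(C)COC(=O)[C@H]21)COC3=O | intermediate
27 | ludongnin A | C=C1C(=O)[C@]23C[C@H]1C[C@@H](O)[C@H]2[C@@]1(CCC[C@@]2(C)COC(=O)[C@H]21)COC3=O | target

## Totals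

Total step count: 23 (West 8, East 9, 6 after the union).
Longest linear sequence: 15 (steps 9–17, then 18–23).

## Three steps most likely to fail

1. **Step 18, the quaternary–tertiary radical coupling.** Risks are steric congestion, face selectivity at C10, and E1cB loss of the oxalate β to the lactone. Fallback: make the bond by two-electron chemistry instead, using a Mukaiyama–Michael addition of a West silyl ketene acetal (C20 at ester oxidation level, C10 nucleophilic) to enone ester 21, then reduce C20 and lactonise.

2. **Step 21, the transannular C-alkylation.** Risks are ether formation by 11-OH, cyclopropane formation from the C16 enolate, and transannular hemiketal formation masking the ketone. Fallback: carry C14 as a protected alcohol, oxidise it to the aldehyde after step 20, close C8–C14 by intramolecular aldol of the β-keto lactone, and remove the C14 hydroxyl by Barton–McCombie deoxygenation.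

3. **Step 14, the regioselective ether opening next to an enone.** Fallback: carry the tetrahydrofuran intact through coupling and SmI2 cleavage, then open it by base-induced retro-oxa-Michael (E1cB) from the C16 enolate. This gives the exo-methylene enone and frees C14-OH in one operation; Appel iodination and the ring closure follow.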